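**Plan**

- Retrosynthesis: the C5 and C7 O–CH3 bonds are cut last. Ring B is then cut in one operation at O1–C8a, C4–C4a and O1–C2, which gives a ring-A aryne (C4a≡C8a) and a C18 2-ynoic acid.
- Enabling feature: O1 and the C4 carbonyl carbon sit on the adjacent ring-A carbons C8a and C4a, and the C5 oxygen next to C4a polarises the C4a≡C8a triple bond. C5 is carried as a methyl ether, not a sulfonate, so the C4a carbanion has no β-leaving group to expel.
- The aryne precursor is cut at O–Tf, at C4a–Si and C8–CH3 (two carbamate-directed metalations) and at C8a–O (C–H borylation/oxidation), back to a 2-methylresorcinol dimethyl ether. The acid is cut at C–CO2H.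
- Forward: ring A is bought and fully substituted in six steps. The chain enters as the ynoic acid in the key step, which also closes ring B, the only ring formed. Global demethylation ends the route.
- Stereochemistry: the target has no stereocentre and no stereogenic double bond, so none has to be set.

Key step: step 8

Remark: chromone numbering (O1, C2 to C8a) is used for ring positions throughout, also in precursors; the C17 terminal alkyne used in step 7 is taken to be a catalogue compound.

**Route**

Step 1
Reactants: 1 2,6-dimethoxytoluene
Product: 3 3,5-dimethoxy-4-methylphenol, via aryl pinacol boronate 2 (not isolated)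
Conditions: [Ir(OMe)(cod)]2 (1.5 mol %), 4,4'-di-tert-butyl-2,2'-bipyridine (3 mol %), B2pin2 (0.6 equiv), THF, 80 °C; then KHSO5 (Oxone), acetone/H2O, rt
Reagents that add atoms: potassium peroxymonosulfate (KHSO5, active component of Oxone), [K+].[O-]S(=O)(=O)OO
Why: Iridium-catalysed C–H borylation is sterically governed and should take the only ring C–H of 1 without an ortho substituent (para to the methyl group), and ipso-oxidation of boronate 2 by peroxymonosulfate then gives the phenol in the same flask (one-pot C–H borylation/oxidation).

Step 2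
Reactants: 3 3,5-dimethoxy-4-methylphenol
Product: 4 3,5-dimethoxy-4-methylphenyl N,N-diethylcarbamate
Conditions: NaH, THF, 0 °C; Et2NC(O)Cl, 0 °C → rt
Reagents that add atoms: N,N-diethylcarbamoyl chloride, CCN(CC)C(Cl)=O
Why: O-Carbamoylation of the sodium phenoxide is a routine acyl substitution and installs the strongest oxygen-based directing group for the two metalations that follow.

Step 3
Reactants: 4 3,5-dimethoxy-4-methylphenyl N,N-diethylcarbamate
Product: 6 3,5-dimethoxy-4-methyl-2-(trimethylsilyl)phenyl N,N-diethylcarbamate, via aryllithium 5 (not isolated)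
Conditions: s-BuLi, TMEDA, THF, −78 °C; Me3SiCl, −78 °C → rt
Reagents that add atoms: chlorotrimethylsilane, C[Si](C)(C)Cl
Why: Directed ortho-metalation, in which the carbamate and the neighbouring methoxy group jointly direct s-BuLi·TMEDA to C2 (C2 and C6 of 4 are equivalent) and aryllithium 5 is silylated at −78 °C before an anionic ortho-Fries shift of the carbamoyl group can set in.

Step 4
Reactants: 6 3,5-dimethoxy-4-methyl-2-(trimethylsilyl)phenyl N,N-diethylcarbamate
Product: 8 3,5-dimethoxy-2,4-dimethyl-6-(trimethylsilyl)phenyl N,N-diethylcarbamate, via aryllithium 7 (not isolated)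
Conditions: s-BuLi, TMEDA, THF, −78 °C; MeI, −78 °C → rt
Reagents that add atoms: iodomethane, CI
Why: Second directed ortho-metalation, in which silicon blocks one ortho position so that the only remaining ring proton (between the carbamate and a methoxy group) is removed, and aryllithium 7 is C-methylated by iodomethane in an SN2 alkylation.

Step 5
Reactants: 8 3,5-dimethoxy-2,4-dimethyl-6-(trimethylsilyl)phenyl N,N-diethylcarbamate
Product: 9 3,5-dimethoxy-2,4-dimethyl-6-(trimethylsilyl)phenol
Conditions: LiAlH4, THF, 0 °C → reflux; aq. KNaC4H4O6 (Rochelle salt) work-up near pH 7; crude phenol carried on without chromatography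
Reagents that add atoms: none
Why: Reductive cleavage of the aryl carbamate, in which the small hydride reaches the doubly flanked carbonyl, the aryloxide is expelled and the amide residue is reduced to the tertiary amine, while the neutral work-up avoids ipso-protonation (protodesilylation) of the electron-rich arylsilane.

Step 6
Reactants: 9 3,5-dimethoxy-2,4-dimethyl-6-(trimethylsilyl)phenol
Product: 10 3,5-dimethoxy-2,4-dimethyl-6-(trimethylsilyl)phenyl trifluoromethanesulfonate
Conditions: Tf2O, pyridine, CH2Cl2, 0 °C → rt
Reagents that add atoms: trifluoromethanesulfonic anhydride, O=S(=O)(OS(=O)(=O)C(F)(F)F)C(F)(F)F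
Why: O-Triflation of the phenol gives the ortho-silylaryl triflate, the standard fluoride-triggered aryne precursor, and the electron-withdrawing sulfonate also makes the C–Si bond less prone to protonolysis.

Step 7
Reactants: 11 1-heptadecyne
Product: 13 octadec-2-ynoic acid, via lithium acetylide 12 (not isolated)
Conditions: n-BuLi, THF, −78 °C; CO2 (gas), −78 °C → rt; aq. HCl
Reagents that add atoms: carbon dioxide, O=C=O
Why: Deprotonation of the terminal alkyne and carboxylation of lithium acetylide 12 with carbon dioxide is a standard route to 2-alkynoic acids.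

Step 8
Reactants: 10 3,5-dimethoxy-2,4-dimethyl-6-(trimethylsilyl)phenyl trifluoromethanesulfonate (1.5 equiv); 13 octadec-2-ynoic acid
Product: 16 5,7-dimethoxy-6,8-dimethyl-2-pentadecyl-4H-chromen-4-one, via aryne 14 (not isolated), via hydroxyaryl ynone 15 (not isolated)
Conditions: CsF (4 equiv), THF, 125 °C, sealed tube
Reagents that add atoms: none
Why: Fluoride deprotonates 13 and removes the silyl group of 10, loss of triflate gives aryne 14 (C4a≡C8a), the carboxylate oxygen adds to C8a, the C4a carbanion attacks the ester carbonyl in a 4-exo-trig step and the benzoxetene alkoxide opens to the phenoxide of ynone 15, so that O1–C8a and C4–C4a arise by net insertion of the aryne into the acid C–O bond. The phenoxide then adds to the alkyne β-carbon in a 6-endo-dig oxa-Michael closure (O1–C2) that forms ring B, and the C3 vinyl anion is protonated by the hydrogen fluoride released when the acid was deprotonated. The closest known reaction type is the CsF-mediated C–O insertion of arynes into carboxylic acids, which gives ortho-hydroxyaryl ketones and, from 3-substituted propiolic acids, 4H-chromen-4-ones directly. No stereocentre is formed. The step needs regioselective O-attack at C8a: the inductively withdrawing C5 methoxy group distorts the aryne so that the carbon remote from it (C8a) is the electrophilic end and the developing C4a anion lies next to the C–O bond, which should outweigh the small steric bias of the C8 methyl group. Because C5 carries an ether and not a sulfonate, the C4a anion can neither expel a β-leaving group to form a second aryne nor undergo sulfonyl migration, so acyl capture only has to outrun protonation, which the aprotic medium and the excess of 10 favour.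

Step 9
Reactants: 16 5,7-dimethoxy-6,8-dimethyl-2-pentadecyl-4H-chromen-4-one
Product: 17 5,7-dihydroxy-6,8-dimethyl-2-pentadecyl-4H-chromen-4-one (CNP0302050.0)
Conditions: BBr3 (6 equiv), CH2Cl2, −78 °C → rt; H2O quench
Reagents that add atoms: none
Why: Lewis-acid ether cleavage, in which BBr3 coordinates each methoxy oxygen and bromide removes the methyl group by SN2, the C5 ether being assisted by chelation to the C4 carbonyl and the C7 ether being twisted out of plane by its two methyl neighbours and therefore basic, while the chromone ring and the alkyl chain are inert.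

**Compound list**

1 | 2,6-dimethoxytoluene | COc1cccc(OC)c1C | starting material
2 | 2-(3,5-dimethoxy-4-methylphenyl)-4,4,5,5-tetramethyl-1,3,2-dioxaborolane | COc1cc(B2OC(C)(C)C(C)(C)O2)cc(OC)c1C | intermediate (not isolated)
3 | 3,5-dimethoxy-4-methylphenol | COc1cc(O)cc(OC)c1C | intermediate
4 | 3,5-dimethoxy-4-methylphenyl N,N-diethylcarbamate | CCN(CC)C(=O)Oc1cc(OC)c(C)c(OC)c1 | intermediate
5 | [6-(diethylcarbamoyloxy)-2,4-dimethoxy-3-methylphenyl]lithium | [Li]c1c(OC)c(C)c(OC)cc1OC(=O)N(CC)CC | intermediate (not isolated)
6 | 3,5-dimethoxy-4-methyl-2-(trimethylsilyl)phenyl N,N-diethylcarbamate | CCN(CC)C(=O)Oc1cc(OC)c(C)c(OC)c1[Si](C)(C)C | intermediate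
7 | [2-(diethylcarbamoyloxy)-4,6-dimethoxy-5-methyl-3-(trimethylsilyl)phenyl]lithium | [Li]c1c(OC)c(C)c(OC)c([Si](C)(C)C)c1OC(=O)N(CC)CC | intermediate (not isolated)
8 | 3,5-dimethoxy-2,4-dimethyl-6-(trimethylsilyl)phenyl N,N-diethylcarbamate | CCN(CC)C(=O)Oc1c(C)c(OC)c(C)c(OC)c1[Si](C)(C)C | intermediate
9 | 3,5-dimethoxy-2,4-dimethyl-6-(trimethylsilyl)phenol | COc1c(C)c(OC)c([Si](C)(C)C)c(O)c1C | intermediate
10 | 3,5-dimethoxy-2,4-dimethyl-6-(trimethylsilyl)phenyl trifluoromethanesulfonate | COc1c(C)c(OC)c([Si](C)(C)C)c(OS(=O)(=O)C(F)(F)F)c1C | intermediate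
11 | 1-heptadecyne | CCCCCCCCCCCCCCCC#C | starting material
12 | lithium heptadec-1-yn-1-ide | CCCCCCCCCCCCCCCC#C[Li] | intermediate (not isolated)
13 | octadec-2-ynoic acid | CCCCCCCCCCCCCCCC#CC(=O)O | intermediate
14 | 3,5-dimethoxy-4,6-dimethylbenzyne (1,2-didehydro-3,5-dimethoxy-4,6-dimethylbenzene) | COC1=C(C)C#CC(OC)=C1C | intermediate (not isolated)
15 | 1-(2-hydroxy-4,6-dimethoxy-3,5-dimethylphenyl)octadec-2-yn-1-one | CCCCCCCCCCCCCCCC#CC(=O)c1c(O)c(C)c(OC)c(C)c1OC | intermediate (not isolated)
16 | 5,7-dimethoxy-6,8-dimethyl-2-pentadecyl-4H-chromen-4-one | CCCCCCCCCCCCCCCc1cc(=O)c2c(OC)c(C)c(OC)c(C)c2o1 | intermediate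
17 | 5,7-dihydroxy-6,8-dimethyl-2-pentadecyl-4H-chromen-4-one | CCCCCCCCCCCCCCCc1cc(=O)c2c(O)c(C)c(O)c(C)c2o1 | target

**Summary**

Total step count: 9. Longest linear sequence: 8 steps (steps 1 to 6, 8 and 9); step 7 is a one-step branch.

Steps most likely to fail:

1. Step 8. The C4a carbanion may be protonated before the 1,3-acyl shift, so that the reaction stops at O-arylation. The carboxylate may also add at C4a instead of C8a if the C8 methyl group erodes the methoxy-directed regiocontrol, or the ynoate may degrade at 125 °C. The fallback sets out from 9 and returns at 16, making the C4–C4a bond by palladium acylation instead of aryne insertion. Ipso-iododesilylation of 9 with ICl (CH2Cl2, −78 °C) should give 2-iodo-3,5-dimethoxy-4,6-dimethylphenol F1. Carbonylative Sonogashira coupling of F1 with alkyne 11 (PdCl2(PPh3)2, Et3N, CO 1 atm, DMF, 80 °C) should give ynone 15, whose phenoxide closes 6-endo-dig under the basic conditions to chromone 16.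

2. Step 5. The trimethylsilyl group may be lost by ipso-protonation during reduction or work-up, because the arylsilane sits ortho and para to three oxygen donors, and reduction of the doubly flanked carbamate may be slow. The fallback sets out from 8 and returns at 10, bypassing 9 and bringing silicon in only after the phenol is free.
   - Reduction of 8 with LiAlH4 followed by a deliberately acidic work-up (aq. HCl) removes carbamate and silicon together and should give 3,5-dimethoxy-2,4-dimethylphenol F2.
   - NBS (MeCN, 0 °C) brominates the single free ring position to give 2-bromo-3,5-dimethoxy-4,6-dimethylphenol F3.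
   - Hexamethyldisilazane (neat, 80 °C) gives (2-bromo-3,5-dimethoxy-4,6-dimethylphenoxy)trimethylsilane F4.
   - n-BuLi (THF, −78 °C) effects bromine–lithium exchange to [2,4-dimethoxy-3,5-dimethyl-6-(trimethylsilyloxy)phenyl]lithium F5, which undergoes the 1,3 O→C silyl shift (retro-Brook rearrangement) to lithium 3,5-dimethoxy-2,4-dimethyl-6-(trimethylsilyl)phenoxide F6.
   - Tf2O added to the same flask triflates F6 to give 10.

3. Step 4. In the crowded aryllithium, deprotonation at a silicon-bound methyl group or 1,3-migration of the carbamoyl group may compete with clean ring methylation. The fallback sets out from 4 and returns at 8, bypassing 6; it makes the C8–CH3 bond by cross-coupling and introduces silicon last.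
   - NBS (1 equiv, MeCN, 0 °C) should give 2-bromo-3,5-dimethoxy-4-methylphenyl N,N-diethylcarbamate F7.
   - Suzuki–Miyaura methylation (MeB(OH)2, Pd(OAc)2, SPhos, K3PO4, toluene/H2O, 100 °C) gives 3,5-dimethoxy-2,4-dimethylphenyl N,N-diethylcarbamate F8.
   - s-BuLi/TMEDA (THF, −78 °C) removes the remaining ring proton between carbamate and methoxy group to give [2-(diethylcarbamoyloxy)-4,6-dimethoxy-3,5-dimethylphenyl]lithium F9. Under these kinetic conditions ring deprotonation is expected to be preferred over lateral metalation of the ortho methyl group.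
   - Me3SiCl then gives 8.

**Further compounds**

F1 | step 8 | 2-iodo-3,5-dimethoxy-4,6-dimethylphenol | COc1c(C)c(OC)c(I)c(O)c1C
F2 | step 5 | 3,5-dimethoxy-2,4-dimethylphenol | COc1cc(O)c(C)c(OC)c1C
F3 | step 5 | 2-bromo-3,5-dimethoxy-4,6-dimethylphenol | COc1c(C)c(OC)c(Br)c(O)c1C
F4 | step 5 | (2-bromo-3,5-dimethoxy-4,6-dimethylphenoxy)trimethylsilane | COc1c(C)c(OC)c(Br)c(O[Si](C)(C)C)c1C
F5 | step 5 | [2,4-dimethoxy-3,5-dimethyl-6-(trimethylsilyloxy)phenyl]lithium | [Li]c1c(OC)c(C)c(OC)c(C)c1O[Si](C)(C)C
F6 | step 5 | lithium 3,5-dimethoxy-2,4-dimethyl-6-(trimethylsilyl)phenoxide | [Li+].[O-]c1c(C)c(OC)c(C)c(OC)c1[Si](C)(C)C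
F7 | step 4 | 2-bromo-3,5-dimethoxy-4-methylphenyl N,N-diethylcarbamate | CCN(CC)C(=O)Oc1cc(OC)c(C)c(OC)c1Br
F8 | step 4 | 3,5-dimethoxy-2,4-dimethylphenyl N,N-diethylcarbamate | CCN(CC)C(=O)Oc1cc(OC)c(C)c(OC)c1C
F9 | step 4 | [2-(diethylcarbamoyloxy)-4,6-dimethoxy-3,5-dimethylphenyl]lithium | [Li]c1c(OC)c(C)c(OC)c(C)c1OC(=O)N(CC)CC
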